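## Retrosynthetic overview
1. Gravicycle (**8**) comes from the tri-O-methyl macrocycle **7** by a final aryl methyl ether cleavage. The benzylic (R)-carbinol must survive this step.
2. The 22-membered ring is closed last, by a photochemical Cu-catalysed C–O macro-etherification between the syringyl-type phenol and a 3-bromo-5-methoxyphenyl bromide (**6** → **7**).
3. Ring A is attached to the chain terminus by hydroboration/B-alkyl Suzuki coupling of a terminal alkene (**3** → **5**).
4. The alkene chain and the carbinol come from Cu-catalysed opening of the (S)-aryl epoxide **1** with an ω-alkenyl Grignard at the terminal CH2. The stereocentre is carried in from **1** and no bond to it is broken.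
5. Both aromatic rings are present in the starting materials, so the only ring formed is the macrocycle, in the last C–C/C–O event before deprotection.

Assumptions:
- The enantiopure (S)-epoxide **1** is bought as a chiral building block and is the only source of chirality.
- 12-Bromododec-1-ene (**2**) and 3,5-dibromoanisole (**4**) are commercial.

## Route

**Step 1**
Reactants: **1** (S)-tert-butyl[2,6-dimethoxy-4-(oxiran-2-yl)phenoxy]dimethylsilane; **2** 12-bromododec-1-ene
Product: **3** (R)-1-[4-(TBSO)-3,5-dimethoxyphenyl]tetradec-13-en-1-ol
Conditions: (i) **2**, Mg, THF, reflux → Grignard; (ii) **1**, CuI (10 mol %), THF, –30 → 0 °C; aq. NH4Cl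
Reagents that add atoms: none
Why: Cu-catalysed Grignard opening of a terminal epoxide occurs by SN2 at the unhindered CH2. The benzylic C–O bond is never broken, so the (S)-epoxide gives the (R)-carbinol (CIP priorities change from O > CH2 > Ar to O > Ar > CH2) with the stereocentre untouched.

**Step 2**
Reactants: **3**; **4** 3,5-dibromoanisole
Product: **5** (R)-14-(3-bromo-5-methoxyphenyl)-1-[4-(TBSO)-3,5-dimethoxyphenyl]tetradecan-1-ol
Conditions: (i) 9-BBN-H (2.3 equiv), THF, 0 °C → rt; (ii) **4** (3 equiv), Pd(dppf)Cl2 (5 mol %), K3PO4, THF/H2O, 65 °C
Reagents that add atoms: none (boron is lost; **4** is a reactant)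
Why: Anti-Markovnikov hydroboration of the terminal alkene (the free OH is simply O-borylated and released on work-up) followed by B-alkyl Suzuki–Miyaura coupling. The excess dibromide limits double coupling, and the carbinol is not involved.

**Step 3**
Reactants: **5**
Product: **6** (R)-14-(3-bromo-5-methoxyphenyl)-1-(4-hydroxy-3,5-dimethoxyphenyl)tetradecan-1-ol
Conditions: TBAF, THF, 0 °C, 30 min
Reagents that add atoms: none
Why: Fluoride removes the aryl TBS ether (silyl-ether deprotection) to give the phenol needed for C–O coupling; the benzylic alcohol and the aryl bromide are untouched.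

**Step 4**
Reactants: **6**
Product: **7** tri-O-methyl gravicycle, (R)-configured 22-membered cyclic diaryl ether
Conditions: CuI (20 mol %), Cs2CO3 (3 equiv), MeCN, 390 nm LEDs, 25 °C, 2 mM, slow addition of **6** over 20 h
Reagents that add atoms: none
Why: Photoinduced Ullmann-type C–O coupling forms the diaryl ether bond that closes the ring; the stereocentre is not involved. Proposed new method: photoexcited Cu(I)–phenoxide transfers an electron to the unactivated aryl bromide, giving an aryl radical and Cu(II)–OAr that collapse to the C–O bond. Because this path is radical-type, it should tolerate the di-ortho-methoxy phenol that is sluggish in thermal oxidative addition/reductive elimination. The closest known reaction is photoinduced Cu-catalysed Ullmann C–O coupling of phenols and aryl halides; it is not known as a macrocyclisation onto a 2,6-dimethoxyphenol to form a 22-membered cyclophane. Phenoxide (pKa about 10) outcompetes the secondary alcohol, and high dilution with slow addition suppresses oligomerisation.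

**Step 5**
Reactants: **7**
Product: **8** Gravicycle
Conditions: NaSEt (10 equiv), DMF, 130 °C, 6 h; then 1 M HCl
Reagents that add atoms: none (ethyl methyl sulfide is the by-product)
Why: SN2 thiolate demethylation of the three aryl methyl ethers (one on ring A, two flanking the ether oxygen on ring B). Unlike BBr3, it does not ionise the electron-rich benzylic alcohol, so the (R)-centre is retained.

## Compound list
1 | (S)-tert-butyl[2,6-dimethoxy-4-(oxiran-2-yl)phenoxy]dimethylsilane | CC(C)(C)[Si](C)(C)Oc1c(OC)cc(cc1OC)[C@H]1CO1 | starting material
2 | 12-bromododec-1-ene | C=CCCCCCCCCCCBr | starting material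
3 | (R)-1-[4-(TBSO)-3,5-dimethoxyphenyl]tetradec-13-en-1-ol | CC(C)(C)[Si](C)(C)Oc1c(OC)cc(cc1OC)[C@H](O)CCCCCCCCCCCC=C | intermediate
4 | 3,5-dibromoanisole | COc1cc(Br)cc(Br)c1 | starting material
5 | (R)-14-(3-bromo-5-methoxyphenyl)-1-[4-(TBSO)-3,5-dimethoxyphenyl]tetradecan-1-ol | CC(C)(C)[Si](C)(C)Oc1c(OC)cc(cc1OC)[C@H](O)CCCCCCCCCCCCCc1cc(Br)cc(OC)c1 | intermediate
6 | (R)-14-(3-bromo-5-methoxyphenyl)-1-(4-hydroxy-3,5-dimethoxyphenyl)tetradecan-1-ol | Oc1c(OC)cc(cc1OC)[C@H](O)CCCCCCCCCCCCCc1cc(Br)cc(OC)c1 | intermediate
7 | tri-O-methyl gravicycle | COc1cc2cc(c1)Oc1c(OC)cc(cc1OC)[C@H](O)CCCCCCCCCCCCC2 | intermediate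
8 | Gravicycle | Oc1cc2cc(c1)Oc1c(O)cc(cc1O)[C@H](O)CCCCCCCCCCCCC2 | target

## Summary
Total steps: 5. Longest linear sequence: 5 (1 → 3 → 5 → 6 → 7 → 8, counting from epoxide **1**).

**Three steps most likely to fail:**
1. **Step 4 (proposed new photo-Cu macro-etherification).** Possible problems are oligomerisation, hydrodebromination, or O-arylation of the benzylic alcohol.
   - Fallback (known chemistry): swap the order of ring closure. First form the diaryl ether intermolecularly by Chan–Lam coupling of the phenol from the alkene (deprotected **3**) with (3-bromo-5-methoxyphenyl)boronic acid. Then hydroborate with 9-BBN and close the ring by intramolecular B-alkyl Suzuki coupling at 1–2 mM.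
2. **Step 1 (epoxide opening).** The electron-rich benzylic epoxide may undergo Lewis-acid-induced Meinwald rearrangement or benzylic attack with partial loss of ee.
   - Fallback: use the (S)-4-bromo-3,5-dimethoxystyrene oxide, whose meta-OMe groups do not stabilise the benzylic cation. After the chain and ring A are installed, convert the 4-Br to 4-OH by Li–Br exchange, B(OMe)3 and H2O2.
3. **Step 5 (demethylation).** Forcing thiolate conditions could cause elimination of the benzylic alcohol or incomplete demethylation of the hindered 2,6-dimethoxy groups.
   - Fallback: acetylate the carbinol, cleave all three methyl ethers with BBr3 at –78 → 0 °C, then remove the acetate with K2CO3/MeOH.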